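**Retrosynthetic overview**

- Feature (benzofuranone numbering): the carbocycle C3a–C4–C5–C6–C7–C7a carries oxygen at C5 (ketone) and at C7a (lactone O1) on either side of the C6=C7 alkene, with the quaternary C3a next to C7a. This is the pattern left by furan's oxygen spanning C5 and C7a in a 7-oxabicyclo[2.2.1]hept-5-ene.
- Enone ⇐ C5 allylic alcohol; γ-lactone (O1–C7a bond, second ring) ⇐ strain-releasing opening of the oxa-bridge at C7a by an acetic acid arm on C3a.
- Acetic acid arm ⇐ one-carbon homologation of the formyl group of the cycloadduct (Wittig enol ether, hydrolysis, Pinnick oxidation).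
- Carbocycle (first ring) ⇐ enantioselective, dearomatising [4+2] of furan with 2-farnesylacrolein, which makes C3a–C7a and C4–C5 and sets C3a.
- 2-Farnesylacrolein ⇐ homofarnesal (Mannich methylenation) ⇐ (E,E)-farnesyl bromide + metalated acetaldehyde tert-butylimine.

Key step: step 4

Assumption (chemistry): the N-protonated (S)-oxazaborolidine is taken to leave open the Si face of the α-carbon of 2-farnesylacrolein (priorities CHO > CH2-farnesyl > =CH2), as the usual pre-transition-state model for 2-substituted acroleins predicts. If the sense proves opposite, the (R)-oxazaborolidine is used and nothing else changes.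

"Farnesyl" below means (2E,6E)-3,7,11-trimethyldodeca-2,6,10-trien-1-yl.

**Route**

Step 1
Reactants: 1 acetaldehyde
Product: 2 (E)-N-tert-butylethanimine
Conditions: t-BuNH2, neat, 0 °C; then KOH pellets, distil
Reagents that add atoms: tert-butylamine, CC(C)(C)N
Why: Imine condensation (Schiff base formation) of an unhindered aldehyde with a primary amine, driven by removal of water; the bulky N-substituent later suppresses self-condensation of the aza-enolate and no stereocentre is involved.

Step 2
Reactants: 2 (E)-N-tert-butylethanimine; 3 (2E,6E)-farnesyl bromide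
Product: 6 homofarnesal [(4E,8E)-5,9,13-trimethyltetradeca-4,8,12-trienal], via lithium aza-enolate 4 (not isolated), via N-tert-butyl homofarnesal imine 5 (not isolated)
Conditions: LiN(iPr)2 (commercial solution), THF, −78 → 0 °C; then 3, −78 → 0 °C; then 1 M aq. oxalic acid, Et2O, rt
Reagents that add atoms: water, O
Why: Metalated-imine (aza-enolate) alkylation: LiN(iPr)2 removes a proton from the C-methyl group, the aza-enolate displaces the primary allylic bromide by SN2 at the unsubstituted terminus so that both E alkenes are kept, and mild acid hydrolysis of the imine releases the γ,δ-unsaturated aldehyde.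

Step 3
Reactants: 6 homofarnesal
Product: 8 2-farnesylacrolein [(4E,8E)-5,9,13-trimethyl-2-methylidenetetradeca-4,8,12-trienal], via Mannich base 7 (not isolated)
Conditions: Eschenmoser's salt (2 equiv), Et3N (3 equiv), CH2Cl2, rt
Reagents that add atoms: Eschenmoser's salt (N,N-dimethylmethylideneammonium iodide), C[N+](C)=C.[I-]
Why: Mannich reaction of the aldehyde enol with the iminium salt followed by base-induced β-elimination of dimethylamine (α-methylenation of an aldehyde); only the α-CH2 is acidic and the isolated alkenes do not take part.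

Step 4
Reactants: 8 2-farnesylacrolein; 9 furan
Product: 10 (1R,2S,4R)-2-farnesyl-7-oxabicyclo[2.2.1]hept-5-ene-2-carbaldehyde (formyl exo, farnesyl endo)
Conditions: 9 (15 equiv), (S)-1-(2-methylphenyl)-3,3-diphenyltetrahydro-1H,3H-pyrrolo[1,2-c][1,3,2]oxazaborole (C24H24BNO, 20 mol%) + HN(SO2CF3)2 (17 mol%), CH2Cl2, −78 °C; Et3N quench at −78 °C, filtration through silica at −20 °C, used at once
Reagents that add atoms: none
Why: The N-protonated oxazaborolidine binds the formyl oxygen of 8, lowers the enal LUMO and lets furan add through its C2 and C5 in a concerted, asynchronous Diels–Alder reaction in which the bond from the enal β-carbon (C4–C5 of the target) leads and the bond to the α-carbon (C3a–C7a) follows. The closest known reactions are chiral Lewis acid-catalysed Diels–Alder additions of furan to 2-haloacroleins and of cyclopentadiene to methacrolein; the α-alkyl enal is a less reactive member of the same class, which is why the strongest catalyst of this family, a large excess of furan and −78 °C are used. The six-membered carbocycle closes by cycloaddition, both σ-bonds forming in one step, as the 7-oxabicyclo[2.2.1]hept-5-ene. C2 of the adduct (later C3a) is set by the catalyst, which leaves the Si face of the enal α-carbon open, while C1 and C4 (later C7a and C5) follow from suprafacial addition across furan and from the exo-formyl transition state that 2-substituted acroleins prefer. Furan is symmetric, so there is no regiochemistry, and only the face selectivity has to be high, because C7a is re-formed in step 8 and C5 is oxidised in step 9, so that an endo-formyl adduct of the same C2 configuration would converge on the same lactone. The unactivated chain alkenes are not dienophiles, and the cold Et3N quench frees the adduct from the Lewis acid before cycloreversion or ring-opening to a 2-alkylated furan can set in.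

Step 5
Reactants: 10 (1R,2S,4R)-2-farnesyl-7-oxabicyclo[2.2.1]hept-5-ene-2-carbaldehyde
Product: 11 (1R,2R,4R)-2-farnesyl-2-(2-methoxyethenyl)-7-oxabicyclo[2.2.1]hept-5-ene (enol ether exo, E/Z mixture at the new alkene)
Conditions: Ph3P(CH2OMe)Cl, KN(SiMe3)2, THF, 0 °C; then cold solution of 10, −78 → 0 °C
Reagents that add atoms: (methoxymethyl)triphenylphosphonium chloride, COC[P+](c1ccccc1)(c1ccccc1)c1ccccc1.[Cl-]
Why: Wittig methoxymethylenation of a non-enolisable aldehyde at low temperature, where cycloreversion is slow; the enol ether geometry is inconsequential, no stereocentre is touched, and once the formyl group is gone the adduct has lost the acceptor that drives the retro-[4+2].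

Step 6
Reactants: 11 (1R,2R,4R)-2-farnesyl-2-(2-methoxyethenyl)-7-oxabicyclo[2.2.1]hept-5-ene
Product: 12 2-[(1R,2R,4R)-2-farnesyl-7-oxabicyclo[2.2.1]hept-5-en-2-yl]acetaldehyde
Conditions: 1 M aq. HCl, THF, 0 °C → rt
Reagents that add atoms: water, O
Why: Acid-catalysed enol ether hydrolysis (C-protonation, hydration of the oxocarbenium ion, loss of methanol) in a large excess of water; dilute acid at or below room temperature should leave the trisubstituted alkenes and the oxa-bridge intact, and no stereocentre is affected.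

Step 7
Reactants: 12 2-[(1R,2R,4R)-2-farnesyl-7-oxabicyclo[2.2.1]hept-5-en-2-yl]acetaldehyde
Product: 13 2-[(1R,2R,4R)-2-farnesyl-7-oxabicyclo[2.2.1]hept-5-en-2-yl]acetic acid
Conditions: NaClO2, NaH2PO4, 2-methyl-2-butene (20 equiv), t-BuOH/H2O, 0 °C → rt
Reagents that add atoms: sodium chlorite, [Na+].[O-]Cl=O
Why: Pinnick oxidation of an aldehyde to the carboxylic acid; chlorite is selective for the formyl group and the excess 2-methyl-2-butene removes HOCl before it can attack the chain alkenes or the strained ring alkene.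

Step 8
Reactants: 13 2-[(1R,2R,4R)-2-farnesyl-7-oxabicyclo[2.2.1]hept-5-en-2-yl]acetic acid
Product: 16 (3aR,5R,7aR)-3a-farnesyl-5-hydroxy-3a,4,5,7a-tetrahydro-1-benzofuran-2(3H)-one (cis ring fusion, OH cis to O1), via trimethylsilyl ester 14 (not isolated), via silyl ether lactone 15 (not isolated)
Conditions: CF3CON(Me)SiMe3 (1.1 equiv), CH2Cl2, rt; then Me3SiOSO2CF3 (0.2 equiv), 2,6-di-tert-butyl-4-methylpyridine (0.3 equiv), −78 → 0 °C; then 1 M aq. HCl, THF, 0 °C
Reagents that add atoms: none
Why: Silyl triflate (Lewis acid) opening of a 7-oxanorbornene with neighbouring-group capture: Me3Si+ on the bridge oxygen ionises the allylic C7a–O bond, the silyl ester carbonyl closes the allyl cation 5-exo to the γ-lactone and passes Me3Si+ on, so the medium stays free of protic acid and the farnesyl alkenes are spared; the five-membered ring can only form cis to the arm on C3a, which sets C7a, while C5 keeps its oxygen (silyl ether, cleaved at work-up) and ionisation at C5 is reversible and unproductive.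

Step 9
Reactants: 16 (3aR,5R,7aR)-3a-farnesyl-5-hydroxy-3a,4,5,7a-tetrahydro-1-benzofuran-2(3H)-one
Product: 17 (3aR,7aR)-3a-farnesyl-3a,7a-dihydro-1-benzofuran-2,5(3H,4H)-dione (CNP0400313.1)
Conditions: Dess–Martin periodinane (1.3 equiv), CH2Cl2, 0 °C → rt
Reagents that add atoms: none
Why: Dess–Martin oxidation of a secondary allylic alcohol to the conjugated enone under near-neutral conditions; C3a is quaternary and the cis ring fusion at C7a is the stable one, so neither stereocentre can be lost.

**Compound list**

1 | acetaldehyde | CC=O | starting material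
2 | (E)-N-tert-butylethanimine | C/C=N/C(C)(C)C | intermediate
3 | (2E,6E)-farnesyl bromide [(2E,6E)-1-bromo-3,7,11-trimethyldodeca-2,6,10-triene] | CC(C)=CCC/C(C)=C/CC/C(C)=C/CBr | starting material
4 | lithium aza-enolate of 2 (lithium N-tert-butyl-N-ethenylamide) | [Li]N(C=C)C(C)(C)C | intermediate
5 | N-tert-butylimine of homofarnesal [(4E,8E)-N-tert-butyl-5,9,13-trimethyltetradeca-4,8,12-trien-1-imine, E at C=N] | CC(C)=CCC/C(C)=C/CC/C(C)=C/CC/C=N/C(C)(C)C | intermediate
6 | homofarnesal [(4E,8E)-5,9,13-trimethyltetradeca-4,8,12-trienal] | CC(C)=CCC/C(C)=C/CC/C(C)=C/CCC=O | intermediate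
7 | Mannich base, (4E,8E)-2-[(dimethylamino)methyl]-5,9,13-trimethyltetradeca-4,8,12-trienal (racemic at C2) | CC(C)=CCC/C(C)=C/CC/C(C)=C/CC(CN(C)C)C=O | intermediate
8 | 2-farnesylacrolein [(4E,8E)-5,9,13-trimethyl-2-methylidenetetradeca-4,8,12-trienal] | CC(C)=CCC/C(C)=C/CC/C(C)=C/CC(=C)C=O | intermediate
9 | furan | c1ccoc1 | starting material
10 | (1R,2S,4R)-2-farnesyl-7-oxabicyclo[2.2.1]hept-5-ene-2-carbaldehyde (formyl exo) | CC(C)=CCC/C(C)=C/CC/C(C)=C/C[C@]1(C=O)C[C@@H]2C=C[C@H]1O2 | intermediate
11 | (1R,2R,4R)-2-farnesyl-2-(2-methoxyethenyl)-7-oxabicyclo[2.2.1]hept-5-ene (E/Z mixture at the enol ether) | CC(C)=CCC/C(C)=C/CC/C(C)=C/C[C@]1(C=COC)C[C@@H]2C=C[C@H]1O2 | intermediate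
12 | 2-[(1R,2R,4R)-2-farnesyl-7-oxabicyclo[2.2.1]hept-5-en-2-yl]acetaldehyde | CC(C)=CCC/C(C)=C/CC/C(C)=C/C[C@]1(CC=O)C[C@@H]2C=C[C@H]1O2 | intermediate
13 | 2-[(1R,2R,4R)-2-farnesyl-7-oxabicyclo[2.2.1]hept-5-en-2-yl]acetic acid | CC(C)=CCC/C(C)=C/CC/C(C)=C/C[C@]1(CC(=O)O)C[C@@H]2C=C[C@H]1O2 | intermediate
14 | trimethylsilyl 2-[(1R,2R,4R)-2-farnesyl-7-oxabicyclo[2.2.1]hept-5-en-2-yl]acetate | CC(C)=CCC/C(C)=C/CC/C(C)=C/C[C@]1(CC(=O)O[Si](C)(C)C)C[C@@H]2C=C[C@H]1O2 | intermediate
15 | (3aR,5R,7aR)-3a-farnesyl-5-(trimethylsilyloxy)-3a,4,5,7a-tetrahydro-1-benzofuran-2(3H)-one | CC(C)=CCC/C(C)=C/CC/C(C)=C/C[C@]12C[C@@H](O[Si](C)(C)C)C=C[C@H]1OC(=O)C2 | intermediate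
16 | (3aR,5R,7aR)-3a-farnesyl-5-hydroxy-3a,4,5,7a-tetrahydro-1-benzofuran-2(3H)-one | CC(C)=CCC/C(C)=C/CC/C(C)=C/C[C@]12C[C@@H](O)C=C[C@H]1OC(=O)C2 | intermediate
17 | (3aR,7aR)-3a-[(2E,6E)-3,7,11-trimethyldodeca-2,6,10-trien-1-yl]-3a,7a-dihydro-1-benzofuran-2,5(3H,4H)-dione | CC(C)=CCC/C(C)=C/CC/C(C)=C/C[C@]12CC(=O)C=C[C@H]1OC(=O)C2 | target

**Step count**

Total: 9 steps. Longest linear sequence: 9 steps (1 → 17).

**Steps most likely to fail**

Step 4. What may go wrong: slow turnover of the α-alkyl enal combined with cycloreversion, collapse of the catalyst-bound adduct to a 2-alkylated furan, or weak facial discrimination. Fallback (sets out from 8 and 9, comes back at 16): the cycloaddition is run without asymmetric induction under forcing achiral activation (neat furan, 15 kbar, rt; or BF3·OEt2, 0.3 equiv, CH2Cl2/furan, −78 → −40 °C). This should give the exo-formyl adduct as the racemate, that is 10 together with ent-10 F1. Steps 5–8 are applied unchanged, so each numbered compound is accompanied by its mirror image: ent-11 F2, ent-12 F3, ent-13 F4, ent-14 F5 (not isolated), ent-15 F6 (not isolated) and ent-16 F7. The racemic secondary allylic alcohol is then resolved by lipase-catalysed acylation (Candida antarctica lipase B, vinyl acetate, t-BuOMe, rt). By the empirical size rule for secondary alcohols, with the C4 methylene that carries the quaternary carbon as the large substituent, ent-16 should be acylated faster, to the acetate of ent-16 F8. Alcohol 16 is left, separated by chromatography and taken into step 9.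

Step 8. What may go wrong: the allyl cation lives long enough for a 1,2-shift from C3a (then aromatisation) or for attack by a chain alkene, adventitious protic acid starts polyene cyclisation, or ionisation at C7a is too slow below 0 °C. Fallback (sets out from 13, comes back at 17): after silylation to 14 as in step 8, the bridge is cleaved by halide delivery instead of through a free cation. Bromodimethylborane Me2BBr (1.5 equiv) with Et3N (0.1 equiv) in CH2Cl2 at −78 °C should open the boron-bound ether at the unhindered allylic terminus C5 with inversion, the oxygen staying on C7a cis to the acetic arm. Aqueous NaHCO3 work-up gives the bromo hydroxy acid F9, which closes by ordinary γ-lactonisation of a cis hydroxy acid (pyridinium p-toluenesulfonate, CH2Cl2, rt) to the bromo lactone F10. Oxidation of the secondary allylic bromide with N-methylmorpholine N-oxide in MeCN (amine-oxide variant of the Kornblum oxidation) then gives enone 17 directly. Material that ionises at C7a under these conditions is captured by the arm as in step 8 and arrives at 16.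

Step 5. What may go wrong: cycloreversion of the aldehyde before the bulky ylide has added to the neopentyl formyl group, or incomplete olefination. Fallback (sets out from 10, comes back at 11): Peterson-type homologation. Methoxy(trimethylsilyl)methyllithium, made from (methoxymethyl)trimethylsilane and sec-butyllithium in THF, is a small and fast nucleophile that should add to 10 at −78 °C. It gives the β-hydroxysilane F11, an adduct that no longer has an acceptor group and cannot cyclorevert. KH in THF at 0 °C then eliminates Me3SiOK to the same enol ether 11.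

**Further compounds**

F1 | step 4 | ent-10, (1S,2R,4S)-2-farnesyl-7-oxabicyclo[2.2.1]hept-5-ene-2-carbaldehyde | CC(C)=CCC/C(C)=C/CC/C(C)=C/C[C@@]1(C=O)C[C@H]2C=C[C@@H]1O2
F2 | step 4 | ent-11, (1S,2S,4S)-2-farnesyl-2-(2-methoxyethenyl)-7-oxabicyclo[2.2.1]hept-5-ene | CC(C)=CCC/C(C)=C/CC/C(C)=C/C[C@@]1(C=COC)C[C@H]2C=C[C@@H]1O2
F3 | step 4 | ent-12, 2-[(1S,2S,4S)-2-farnesyl-7-oxabicyclo[2.2.1]hept-5-en-2-yl]acetaldehyde | CC(C)=CCC/C(C)=C/CC/C(C)=C/C[C@@]1(CC=O)C[C@H]2C=C[C@@H]1O2
F4 | step 4 | ent-13, 2-[(1S,2S,4S)-2-farnesyl-7-oxabicyclo[2.2.1]hept-5-en-2-yl]acetic acid | CC(C)=CCC/C(C)=C/CC/C(C)=C/C[C@@]1(CC(=O)O)C[C@H]2C=C[C@@H]1O2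
F5 | step 4 | ent-14, trimethylsilyl ester of F4 | CC(C)=CCC/C(C)=C/CC/C(C)=C/C[C@@]1(CC(=O)O[Si](C)(C)C)C[C@H]2C=C[C@@H]1O2
F6 | step 4 | ent-15, (3aS,5S,7aS)-3a-farnesyl-5-(trimethylsilyloxy)-3a,4,5,7a-tetrahydro-1-benzofuran-2(3H)-one | CC(C)=CCC/C(C)=C/CC/C(C)=C/C[C@@]12C[C@H](O[Si](C)(C)C)C=C[C@@H]1OC(=O)C2
F7 | step 4 | ent-16, (3aS,5S,7aS)-3a-farnesyl-5-hydroxy-3a,4,5,7a-tetrahydro-1-benzofuran-2(3H)-one | CC(C)=CCC/C(C)=C/CC/C(C)=C/C[C@@]12C[C@H](O)C=C[C@@H]1OC(=O)C2
F8 | step 4 | acetate of ent-16, (3aS,5S,7aS)-3a-farnesyl-2-oxo-2,3,3a,4,5,7a-hexahydro-1-benzofuran-5-yl acetate | CC(C)=CCC/C(C)=C/CC/C(C)=C/C[C@@]12C[C@H](OC(C)=O)C=C[C@@H]1OC(=O)C2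
F9 | step 8 | bromo hydroxy acid, 2-[5-bromo-1-farnesyl-2-hydroxycyclohex-3-en-1-yl]acetic acid (OH cis to the acetic arm, Br trans to OH) | CC(C)=CCC/C(C)=C/CC/C(C)=C/C[C@]1(CC(=O)O)C[C@H](Br)C=C[C@H]1O
F10 | step 8 | bromo lactone, (3aS,5S,7aR)-5-bromo-3a-farnesyl-3a,4,5,7a-tetrahydro-1-benzofuran-2(3H)-one (cis ring fusion, Br trans to O1) | CC(C)=CCC/C(C)=C/CC/C(C)=C/C[C@]12C[C@H](Br)C=C[C@H]1OC(=O)C2
F11 | step 5 | β-hydroxysilane, 1-[(1R,4R)-2-farnesyl-7-oxabicyclo[2.2.1]hept-5-en-2-yl]-2-methoxy-2-(trimethylsilyl)ethanol (side chain exo, ring configuration as in 10; mixture at the two new centres) | CC(C)=CCC/C(C)=C/CC/C(C)=C/C[C@]1(C(O)C(OC)[Si](C)(C)C)C[C@@H]2C=C[C@H]1O2
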